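## Structural features

The target 25 is an achiral hexameric phlorotannin: six benzene rings A to F joined in a row by five diaryl ether oxygens, with fifteen free phenolic hydroxyls and no carbon substituent. Rings A (2,4,6-trihydroxyphenyl) and F (3,4,5-trihydroxyphenyl) end the chain, rings B, D and E are 3,5-dihydroxy-1,4-phenylene units, and ring C is pentaoxygenated, with ether oxygens on the adjacent carbons C1 and C6, hydroxyls on C3 to C5 and its only hydrogen on C2. There is no stereocentre and no hindered axis, so the task is one of regiochemistry and of making crowded, electron-rich aryl ethers. A1, B4, D4 and E4 are each flanked by two oxygenated carbons and C6 by C1–O and C5–O, whereas B1, D1, E1 and F1 carry two ortho hydrogens. The free polyphenol is oxidised easily in air, most of all as a phenoxide, so every hydroxyl stays masked until the last step; on the way, the β-keto ester 17 is acid-sensitive (cyclodehydration onto C2–H to a benzofuran) and the chloroacrylate 20 is moisture-sensitive. The real difficulty lies in the B–C region, where the hindered B4 oxygen must be joined to the unsymmetrical ring C. The key step uses the oxygen pattern of ring B: hydroxyls on B3 and B5, an aryloxy group between them on B4 and a second one on B1. This is the pattern of a resorcylate assembled from a 4-aryloxy-3-oxobutanoate (B6, B5, B4) and a 3-aryloxyacrylate (B1, B2, B3), so both ether bonds of ring B are made before the ring exists. A ring-by-ring check of the atom mapping of this annulation against 25 showed the connectivity of 17, 20 and 22 to be correct; only the ester group at B6 and the base sequence were redesigned.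

## Logic of the disconnections

25 to 24: thirteen O–CH3 bonds are cut. Methyl ethers are the smallest masks, survive copper catalysis, peracid, base and acid, and all building blocks are available in this form. The gain is a stable, chromatographable precursor. The forward step must cleave every methyl ether without touching a diaryl ether, and must be worked up without air.

24 to 22: the B6–carboxyl bond is cut. The carboxyl group is the activating group that the annulation needs. A methyl ester on the chelated, doubly ortho-substituted resorcylate would have to be removed with hot hydroxide; a tert-butyl ester leaves with acid, and the resulting 2,4-dihydroxy-6-aryloxybenzoic acid loses CO2 on warming. The forward step needs a trap for the tert-butyl cation, because ring A is a strong nucleophile.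

22 to 17 and 20: the B6–B1 and B4–B3 bonds are cut. This splits the hexamer into a tetramer and a monomer and traces the two ether oxygens on ring B back to carbons that are not yet aromatic. The forward step must add the central carbon of 17 to the chlorine-bearing carbon of 20 and close through the γ carbon rather than through oxygen.

20 to 18 and 19: the vinylic C–O bond (later B1–O) is cut. The hindered phenol 18 is the nucleophile and an activated gem-dichloroalkene the electrophile, so no aryl–oxygen coupling is needed for the A–B ether. The forward step must stop after one chloride has been replaced.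

17 to 15 and 16: the O–CH2 bond (later B4–O) is cut. The crowded B4 oxygen is introduced by alkylation at a primary sp3 carbon. The forward step must avoid self-condensation of 16 and any acid.

15 to 14, and 14 to 12 and 13: the benzyl O–CH2 bond, then the F1–O bond are cut. The benzyl group differentiates the C1 oxygen from the C6 oxygen through the whole chain assembly. The ether is cut on the side of the unhindered ring, so the forward coupling uses the 2,6-dimethoxyphenol as nucleophile and an aryl iodide without ortho substituents.

12 to 10, and 10 to 9 and 6: the E4–O bond is traced to E4–CHO, then the E1–O bond is cut. The formyl group of 6 is a masked hydroxyl that also activates the para bromide. Each ring then costs two steps and no protecting group. The forward oxidation needs aryl rather than hydride migration, which two ortho methoxy groups and a para aryloxy group favour.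

9 to 7, and 7 to 5 and 6: the same pair of operations forms the D4 hydroxyl and the C6–O–D1 ether. The demand is highest here, because the phenol 5 has two ortho substituents and a very electron-rich ring.

5 to 3, 3 to 2, 2 to 1: the C6–O bond is traced to C6–CHO, the benzyl group is removed and the formyl group is taken off the ring. The C1 oxygen is the hydroxyl of 1; the C6 oxygen enters as a formyl group ortho to it. The two ortho positions of 1 are equivalent, so the formylation has no regiochemical choice.

## Other disconnections considered

Alternative 1: The cut is at the two ether bonds of ring C, C1–O and C6–O, on the ring C side. In the forward sense the cyclopentadienylruthenium complex A1 of 4,5-dichloro-1,2,3-trimethoxybenzene (divalent ruthenium) would react in one pot first with the phenoxide of the AB phenol A2 and then with that of the DEF phenol A3. This would give the complex A4, from which the metal would be released before global demethylation.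
- In its favour: substitution on cationic ruthenium arenes is reliable for hindered, electron-rich diaryl ethers under mild base, and the plan joins three fragments at once.
- Against it: the two chlorides differ only in their neighbours (C2–H beside C1, C5–OMe beside C6). Only the order of addition and the bulk of A2 would decide the regiochemistry, and a regioisomer with the halves exchanged would be very hard to separate.
- Against it also: the second substitution takes place on a ring that already carries a donor. Ruthenium is needed in stoichiometric amount, a decomplexation step is added, and A3 still needs the same copper etherifications as 15.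
- Comparison: the bond-forming event is mechanistically simpler than the Michael–Claisen cascade, and convergence is better (a longest sequence of about nine steps against thirteen); on both points the alternative is the better. The total step count would be about equal. The chosen plan is better in regiochemical security, because C1 and C6 are differentiated from step 2 on and ring B is fixed by the annulation, and it has thirteen rather than fifteen methyl ethers to cleave.

Alternative 2: The cut is at ten phenolic C–O bonds, each traced back to an aryl–CHO bond. The formyl groups ortho to A1, B4, C6, D4 and E4 would allow every ether to be made by substitution of a halide on an arene dialdehyde. The key step would be peracid oxidation of the decaaldehyde A5 and methanolysis of the ten formates to the decaphenol A6.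
- In its favour: the crowded carbons become activated electrophiles, no metal is needed, and only five methyl ethers remain for the last step. On the last point it is the better plan.
- Against it: ten aryl migrations must succeed in one molecule. Each formyl group has a single ortho aryloxy donor and at first sits on a ring with other formyl groups, the situation in which hydride migration to the carboxylic acid competes. One wrong event would give a by-product that differs from A6 in a single group.
- Against it also: the diformyl diaryl ethers are themselves electrophiles, so aryloxide exchange could scramble the chain during assembly, and the ring C monomer is a hexasubstituted benzene that would need its own synthesis.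
- Comparison: the chosen plan uses the same oxidation three times, each on a single 2,6-dialkoxybenzaldehyde, the favourable case. Its step count should be lower, and it does not depend on a tenfold transformation.

Alternative 3: The cut is at three carbon–carbon bonds of ring C (C2–C3, C1–C6, C3–C4). Heating the ethynyl ether A7, made from A2, with the cyclobutenone A8, made from A3, would run the Danheiser sequence: opening to a vinylketene, [2+2] addition to the ynol ether, a second opening and a six-electron closure. The product would be A9, with a free C3 hydroxyl and a C4 silyl ether.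
- In its favour: like the chosen plan it builds a crowded ring from non-aromatic pieces that already carry the ethers, and the pericyclic sequence fixes the pattern of ring C without any directing effect. On regiocontrol it is the equal of the chosen annulation.
- In its favour also: it needs neither base nor metal, joins two halves of similar size, and avoids the copper etherification at the doubly ortho-substituted C6 oxygen (step 4 here). On that point it is the better plan.
- Against it: A8 is a cyclobutenone with three oxygen substituents carrying the whole DEF unit. Its synthesis needs a regioselective substitution, a regioselective reduction of one of two similar carbonyl groups and a silylation. Its vinylketene is deactivated by three donors towards the electron-rich A7, and A7 is a hindered, thermally sensitive ynol ether that costs two extra steps.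
- Comparison: the total step count would be about equal and the longest sequence shorter. The chosen plan is better in the accessibility of its annulation partners, since 17 and 20 each come in one step from purchasable reagents.

Key step: step 12

Assumption: 25 has no stereocentre, the alkene geometry of 20 is left open because it is erased in step 12, and 4-bromo-2,6-dimethoxybenzaldehyde 6 is taken as a purchasable building block.

Abbreviation in names: "CDEF-aryloxy" = 2-{3,5-dimethoxy-4-[3,5-dimethoxy-4-(3,4,5-trimethoxyphenoxy)phenoxy]phenoxy}-3,4,5-trimethoxyphenoxy.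

## Route

Step 1
Reactants: 1 3,4,5-trimethoxyphenol
Product: 2 6-hydroxy-2,3,4-trimethoxybenzaldehyde
Conditions: MgCl2, Et3N, (CH2O)n, MeCN, reflux; then 1 M HCl
Reagents that add atoms: paraformaldehyde (as formaldehyde), C=O
Why: Magnesium-mediated ortho-formylation of a phenol; the magnesium phenoxide delivers formaldehyde to the ortho carbon and a second formaldehyde oxidises the benzylic alkoxide. Both ortho positions of 1 are equivalent and the para position is blocked, so only one aldehyde can form.

Step 2
Reactants: 2 6-hydroxy-2,3,4-trimethoxybenzaldehyde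
Product: 3 6-(benzyloxy)-2,3,4-trimethoxybenzaldehyde
Conditions: BnBr, K2CO3, DMF, 50 °C
Reagents that add atoms: benzyl bromide, BrCc1ccccc1
Why: Williamson etherification of the only hydroxyl; the benzyl group marks the future C1 oxygen and is stable to copper catalysis, peracid and acid-catalysed methanolysis.

Step 3
Reactants: 3 6-(benzyloxy)-2,3,4-trimethoxybenzaldehyde
Product: 5 6-(benzyloxy)-2,3,4-trimethoxyphenol, via aryl formate 4 (not isolated)
Conditions: mCPBA, CH2Cl2, 0 °C to rt; then MeOH, HCl (cat.), rt
Reagents that add atoms: mCPBA (3-chloroperoxybenzoic acid), O=C(OO)c1cccc(Cl)c1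
Why: Baeyer–Villiger (Dakin-type) oxidation; two ortho alkoxy groups and a para methoxy group make the aryl group migrate in preference to hydride, and the formate is methanolysed under acid so that no air-sensitive phenoxide is formed.

Step 4
Reactants: 5 6-(benzyloxy)-2,3,4-trimethoxyphenol; 6 4-bromo-2,6-dimethoxybenzaldehyde
Product: 7 4-[6-(benzyloxy)-2,3,4-trimethoxyphenoxy]-2,6-dimethoxybenzaldehyde
Conditions: CuI (10 mol %), picolinic acid (20 mol %), K3PO4, DMSO, 90 °C, Ar
Reagents that add atoms: none
Why: Ullmann-type copper-catalysed O-arylation; the picolinate-ligated copper phenoxide tolerates two ortho substituents on the phenol, and the bromide of 6 has no ortho substituent and is activated by the para formyl group. This forms the C6–O–D1 ether with the crowded partner as the nucleophile.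

Step 5
Reactants: 7 4-[6-(benzyloxy)-2,3,4-trimethoxyphenoxy]-2,6-dimethoxybenzaldehyde
Product: 9 4-[6-(benzyloxy)-2,3,4-trimethoxyphenoxy]-2,6-dimethoxyphenol, via aryl formate 8 (not isolated)
Conditions: mCPBA, CH2Cl2, 0 °C to rt; then MeOH, HCl (cat.), rt
Reagents that add atoms: mCPBA (3-chloroperoxybenzoic acid), O=C(OO)c1cccc(Cl)c1
Why: Baeyer–Villiger oxidation of a 2,6-dimethoxy-4-aryloxybenzaldehyde, the most favourable case for aryl migration; it unveils the D4 hydroxyl for the next coupling.

Step 6
Reactants: 9 4-[6-(benzyloxy)-2,3,4-trimethoxyphenoxy]-2,6-dimethoxyphenol; 6 4-bromo-2,6-dimethoxybenzaldehyde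
Product: 10 4-{4-[6-(benzyloxy)-2,3,4-trimethoxyphenoxy]-2,6-dimethoxyphenoxy}-2,6-dimethoxybenzaldehyde
Conditions: CuI (10 mol %), picolinic acid (20 mol %), K3PO4, DMSO, 90 °C, Ar
Reagents that add atoms: none
Why: Second Ullmann-type O-arylation of the same kind as step 4, with a 2,6-dimethoxyphenol as nucleophile and the activated, unhindered bromide 6; it forms the D4–O–E1 ether.

Step 7
Reactants: 10 4-{4-[6-(benzyloxy)-2,3,4-trimethoxyphenoxy]-2,6-dimethoxyphenoxy}-2,6-dimethoxybenzaldehyde
Product: 12 4-{4-[6-(benzyloxy)-2,3,4-trimethoxyphenoxy]-2,6-dimethoxyphenoxy}-2,6-dimethoxyphenol, via aryl formate 11 (not isolated)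
Conditions: mCPBA, CH2Cl2, 0 °C to rt; then MeOH, HCl (cat.), rt
Reagents that add atoms: mCPBA (3-chloroperoxybenzoic acid), O=C(OO)c1cccc(Cl)c1
Why: Baeyer–Villiger oxidation as in step 5; it unveils the E4 hydroxyl.

Step 8
Reactants: 12 4-{4-[6-(benzyloxy)-2,3,4-trimethoxyphenoxy]-2,6-dimethoxyphenoxy}-2,6-dimethoxyphenol; 13 5-iodo-1,2,3-trimethoxybenzene
Product: 14 1-(benzyloxy)-2-{3,5-dimethoxy-4-[3,5-dimethoxy-4-(3,4,5-trimethoxyphenoxy)phenoxy]phenoxy}-3,4,5-trimethoxybenzene
Conditions: CuI (10 mol %), picolinic acid (20 mol %), K3PO4, DMSO, 90 °C, Ar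
Reagents that add atoms: none
Why: Third Ullmann-type O-arylation; the iodide makes up for the missing activating group of ring F, and 13 has no ortho substituent.

Step 9
Reactants: 14 1-(benzyloxy)-2-{3,5-dimethoxy-4-[3,5-dimethoxy-4-(3,4,5-trimethoxyphenoxy)phenoxy]phenoxy}-3,4,5-trimethoxybenzene
Product: 15 2-{3,5-dimethoxy-4-[3,5-dimethoxy-4-(3,4,5-trimethoxyphenoxy)phenoxy]phenoxy}-3,4,5-trimethoxyphenol
Conditions: H2 (1 atm), 10% Pd/C, EtOAc–MeOH, rt
Reagents that add atoms: none
Why: Hydrogenolysis of the single benzyl ether under neutral conditions; aryl methyl ethers and diaryl ethers are inert, and the C1 hydroxyl is set free.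

Step 10
Reactants: 15 2-{3,5-dimethoxy-4-[3,5-dimethoxy-4-(3,4,5-trimethoxyphenoxy)phenoxy]phenoxy}-3,4,5-trimethoxyphenol; 16 tert-butyl 4-chloro-3-oxobutanoate
Product: 17 tert-butyl 4-(CDEF-aryloxy)-3-oxobutanoate
Conditions: NaH (2.2 equiv), THF–DMF, 0 °C; then 16, 0 °C to rt; aq NH4Cl
Reagents that add atoms: none
Why: Williamson O-alkylation of the phenoxide by the primary chloride; the second equivalent of hydride holds 16 and then 17 as their enolates, which suppresses self-condensation. The neutral work-up avoids the acid-catalysed cyclodehydration of 17 onto C2–H.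

Step 11
Reactants: 18 2,4,6-trimethoxyphenol; 19 methyl 3,3-dichloroprop-2-enoate
Product: 20 methyl 3-chloro-3-(2,4,6-trimethoxyphenoxy)prop-2-enoate
Conditions: K2CO3, 19 (1.5 equiv), MeCN, 0 °C to rt
Reagents that add atoms: none
Why: Nucleophilic vinylic substitution (addition–elimination) of one chloride of a β,β-dichloroacrylate by a phenoxide. The aryloxy group introduced is a donor and the 2,6-dimethoxyphenoxide is bulky, so the second substitution should be much slower than the first.

Step 12
Reactants: 17 tert-butyl 4-(CDEF-aryloxy)-3-oxobutanoate; 20 methyl 3-chloro-3-(2,4,6-trimethoxyphenoxy)prop-2-enoate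
Product: 22 tert-butyl 3-(CDEF-aryloxy)-2,4-dihydroxy-6-(2,4,6-trimethoxyphenoxy)benzoate, via glutaconate adduct 21 (not isolated)
Conditions: NaH (2.2 equiv), THF, 0 °C to rt; then NaOMe (2 equiv), MeOH, 60 °C; AcOH quench
Reagents that add atoms: none
Why: NaH turns 17 into its sodium enolate, whose central carbon adds to the chlorine-bearing β carbon of 20; the ester enolate so formed expels chloride (addition–elimination, B6–B1 bond), and the very acidic adduct 21 is held as its delocalised anion by the second equivalent of hydride. Methoxide in methanol at 60 °C then reversibly removes a γ proton, acidified by the ketone and by the aryloxy group, and this carbon attacks the methyl ester of the former acrylate in a 6-exo-trig Claisen closure (B4–B3 bond); loss of methoxide and enolisation give the aromatic resorcylate, which leaves all equilibria as its phenoxide. The closest known reaction type is the alkoxide-mediated Michael–Claisen condensation of acetoacetates with crotonates, β-chloro- or β-alkoxyacrylates and ynoates, which gives dihydroresorcylates and resorcylates. No stereocentre is formed, and the geometry of 20 is irrelevant because the anion of 21 can rotate about the former double bond. The selectivity needed is conjugate addition by the central carbon and acylation by the γ carbon: the first follows from the much higher acidity of the central position, the second from the γ carbon being the only carbon nucleophile that can reach the ester through a six-membered transition state. Closure through the enolate oxygen to a 2-pyranone is reversible under methoxide, whereas carbon closure ends in an aromatic phenoxide. Chloride leaves in preference to the aryloxide because it is by far the weaker base, and the tert-butyl ester is not attacked by methoxide, so the ester groups do not scramble.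

Step 13
Reactants: 22 tert-butyl 3-(CDEF-aryloxy)-2,4-dihydroxy-6-(2,4,6-trimethoxyphenoxy)benzoate
Product: 24 2-(CDEF-aryloxy)-5-(2,4,6-trimethoxyphenoxy)benzene-1,3-diol, via resorcylic acid 23 (not isolated)
Conditions: TFA–CH2Cl2 (1:3), Et3SiH (3 equiv), 0 °C to rt; concentrate; dioxane–H2O, 80 °C
Reagents that add atoms: none
Why: Acidolysis of the tert-butyl ester, with the silane reducing the tert-butyl cation before it can alkylate ring A, followed by protodecarboxylation. A benzoic acid with oxygen donors on both ortho carbons and the para carbon is protonated at the ipso carbon and loses CO2 on gentle heating.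

Step 14
Reactants: 24 2-(CDEF-aryloxy)-5-(2,4,6-trimethoxyphenoxy)benzene-1,3-diol
Product: 25 2-[4-(2-{4-[3,5-dihydroxy-4-(3,4,5-trihydroxyphenoxy)phenoxy]-3,5-dihydroxyphenoxy}-3,4,5-trihydroxyphenoxy)-3,5-dihydroxyphenoxy]benzene-1,3,5-triol
Conditions: BBr3 (30 equiv), CH2Cl2, −78 °C to rt, Ar; MeOH quench, evaporation, degassed aq work-up
Reagents that add atoms: none
Why: Lewis-acid cleavage of all thirteen aryl methyl ethers (boron coordination, then attack of bromide on the methyl carbon); diaryl ethers have no alkyl carbon to attack and are retained. Removal of boron as its methyl ester and work-up under argon protect the polyphenol.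

## Compound list

1 | 3,4,5-trimethoxyphenol | COc1cc(O)cc(OC)c1OC | starting material
2 | 6-hydroxy-2,3,4-trimethoxybenzaldehyde | O=Cc1c(O)cc(OC)c(OC)c1OC | intermediate
3 | 6-(benzyloxy)-2,3,4-trimethoxybenzaldehyde | O=Cc1c(OCc2ccccc2)cc(OC)c(OC)c1OC | intermediate
4 | 6-(benzyloxy)-2,3,4-trimethoxyphenyl formate | O=COc1c(OCc2ccccc2)cc(OC)c(OC)c1OC | intermediate
5 | 6-(benzyloxy)-2,3,4-trimethoxyphenol | Oc1c(OCc2ccccc2)cc(OC)c(OC)c1OC | intermediate
6 | 4-bromo-2,6-dimethoxybenzaldehyde | COc1cc(Br)cc(OC)c1C=O | starting material
7 | 4-[6-(benzyloxy)-2,3,4-trimethoxyphenoxy]-2,6-dimethoxybenzaldehyde | O=Cc1c(OC)cc(Oc2c(OCc3ccccc3)cc(OC)c(OC)c2OC)cc1OC | intermediate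
8 | 4-[6-(benzyloxy)-2,3,4-trimethoxyphenoxy]-2,6-dimethoxyphenyl formate | O=COc1c(OC)cc(Oc2c(OCc3ccccc3)cc(OC)c(OC)c2OC)cc1OC | intermediate
9 | 4-[6-(benzyloxy)-2,3,4-trimethoxyphenoxy]-2,6-dimethoxyphenol | Oc1c(OC)cc(Oc2c(OCc3ccccc3)cc(OC)c(OC)c2OC)cc1OC | intermediate
10 | 4-{4-[6-(benzyloxy)-2,3,4-trimethoxyphenoxy]-2,6-dimethoxyphenoxy}-2,6-dimethoxybenzaldehyde | O=Cc1c(OC)cc(Oc2c(OC)cc(Oc3c(OCc4ccccc4)cc(OC)c(OC)c3OC)cc2OC)cc1OC | intermediate
11 | 4-{4-[6-(benzyloxy)-2,3,4-trimethoxyphenoxy]-2,6-dimethoxyphenoxy}-2,6-dimethoxyphenyl formate | O=COc1c(OC)cc(Oc2c(OC)cc(Oc3c(OCc4ccccc4)cc(OC)c(OC)c3OC)cc2OC)cc1OC | intermediate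
12 | 4-{4-[6-(benzyloxy)-2,3,4-trimethoxyphenoxy]-2,6-dimethoxyphenoxy}-2,6-dimethoxyphenol | Oc1c(OC)cc(Oc2c(OC)cc(Oc3c(OCc4ccccc4)cc(OC)c(OC)c3OC)cc2OC)cc1OC | intermediate
13 | 5-iodo-1,2,3-trimethoxybenzene | COc1cc(I)cc(OC)c1OC | starting material
14 | 1-(benzyloxy)-2-{3,5-dimethoxy-4-[3,5-dimethoxy-4-(3,4,5-trimethoxyphenoxy)phenoxy]phenoxy}-3,4,5-trimethoxybenzene | COc1cc(Oc2c(OC)cc(Oc3c(OC)cc(Oc4c(OCc5ccccc5)cc(OC)c(OC)c4OC)cc3OC)cc2OC)cc(OC)c1OC | intermediate
15 | 2-{3,5-dimethoxy-4-[3,5-dimethoxy-4-(3,4,5-trimethoxyphenoxy)phenoxy]phenoxy}-3,4,5-trimethoxyphenol | COc1cc(Oc2c(OC)cc(Oc3c(OC)cc(Oc4c(O)cc(OC)c(OC)c4OC)cc3OC)cc2OC)cc(OC)c1OC | intermediate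
16 | tert-butyl 4-chloro-3-oxobutanoate | CC(C)(C)OC(=O)CC(=O)CCl | starting material
17 | tert-butyl 4-(2-{3,5-dimethoxy-4-[3,5-dimethoxy-4-(3,4,5-trimethoxyphenoxy)phenoxy]phenoxy}-3,4,5-trimethoxyphenoxy)-3-oxobutanoate | CC(C)(C)OC(=O)CC(=O)COc1cc(OC)c(OC)c(OC)c1Oc1cc(OC)c(Oc2cc(OC)c(Oc3cc(OC)c(OC)c(OC)c3)c(OC)c2)c(OC)c1 | intermediate
18 | 2,4,6-trimethoxyphenol | COc1cc(OC)c(O)c(OC)c1 | starting material
19 | methyl 3,3-dichloroprop-2-enoate | COC(=O)C=C(Cl)Cl | starting material
20 | methyl 3-chloro-3-(2,4,6-trimethoxyphenoxy)prop-2-enoate (alkene geometry undefined) | COC(=O)C=C(Cl)Oc1c(OC)cc(OC)cc1OC | intermediate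
21 | 5-tert-butyl 1-methyl 4-[(CDEF-aryloxy)acetyl]-3-(2,4,6-trimethoxyphenoxy)pent-2-enedioate (racemic at C4, alkene geometry undefined, present as its sodium enolate) | COC(=O)C=C(Oc1c(OC)cc(OC)cc1OC)C(C(=O)OC(C)(C)C)C(=O)COc1cc(OC)c(OC)c(OC)c1Oc1cc(OC)c(Oc2cc(OC)c(Oc3cc(OC)c(OC)c(OC)c3)c(OC)c2)c(OC)c1 | intermediate
22 | tert-butyl 3-(2-{3,5-dimethoxy-4-[3,5-dimethoxy-4-(3,4,5-trimethoxyphenoxy)phenoxy]phenoxy}-3,4,5-trimethoxyphenoxy)-2,4-dihydroxy-6-(2,4,6-trimethoxyphenoxy)benzoate | CC(C)(C)OC(=O)c1c(O)c(Oc2cc(OC)c(OC)c(OC)c2Oc2cc(OC)c(Oc3cc(OC)c(Oc4cc(OC)c(OC)c(OC)c4)c(OC)c3)c(OC)c2)c(O)cc1Oc1c(OC)cc(OC)cc1OC | intermediate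
23 | 3-(2-{3,5-dimethoxy-4-[3,5-dimethoxy-4-(3,4,5-trimethoxyphenoxy)phenoxy]phenoxy}-3,4,5-trimethoxyphenoxy)-2,4-dihydroxy-6-(2,4,6-trimethoxyphenoxy)benzoic acid | OC(=O)c1c(O)c(Oc2cc(OC)c(OC)c(OC)c2Oc2cc(OC)c(Oc3cc(OC)c(Oc4cc(OC)c(OC)c(OC)c4)c(OC)c3)c(OC)c2)c(O)cc1Oc1c(OC)cc(OC)cc1OC | intermediate
24 | 2-(2-{3,5-dimethoxy-4-[3,5-dimethoxy-4-(3,4,5-trimethoxyphenoxy)phenoxy]phenoxy}-3,4,5-trimethoxyphenoxy)-5-(2,4,6-trimethoxyphenoxy)benzene-1,3-diol | COc1cc(OC)c(Oc2cc(O)c(Oc3cc(OC)c(OC)c(OC)c3Oc3cc(OC)c(Oc4cc(OC)c(Oc5cc(OC)c(OC)c(OC)c5)c(OC)c4)c(OC)c3)c(O)c2)c(OC)c1 | intermediate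
25 | 2-[4-(2-{4-[3,5-dihydroxy-4-(3,4,5-trihydroxyphenoxy)phenoxy]-3,5-dihydroxyphenoxy}-3,4,5-trihydroxyphenoxy)-3,5-dihydroxyphenoxy]benzene-1,3,5-triol (CNP0270681.0) | Oc1cc(O)c(Oc2cc(O)c(Oc3cc(O)c(O)c(O)c3Oc3cc(O)c(Oc4cc(O)c(Oc5cc(O)c(O)c(O)c5)c(O)c4)c(O)c3)c(O)c2)c(O)c1 | target

## Step count and least certain steps

Total: 14 steps. Longest linear sequence: 13 steps (steps 1 to 10, then 12, 13 and 14); step 11 runs in parallel.

Step 12 (key step).
- Risk: the conjugate addition–elimination may be slow or misdirected at the β carbon of 20, which is hindered and deactivated by its aryloxy donor. Exchange of chloride or aryloxide by methoxide, or hydrolysis, could then compete. Second in likelihood is ring closure through the enolate oxygen instead of the γ carbon.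
- Fallback: replace the acceptor by an ynoate that has no leaving group and an unhindered sp carbon. Setting out from 18, reaction with trichloroethylene and K2CO3 in DMF would give 2-{[(E)-1,2-dichloroethenyl]oxy}-1,3,5-trimethoxybenzene F1. Treatment with n-BuLi (2.2 equiv) at −78 °C and then methyl chloroformate would give methyl 3-(2,4,6-trimethoxyphenoxy)prop-2-ynoate F2. Conjugate addition of the enolate of 17 to F2 gives the anion of 21 directly, and the same Claisen closure returns to the route at 22.

Step 11.
- Risk: over-substitution to the bis(aryloxy)acrylate, and hydrolysis of 20 during isolation, because the product is still an activated vinylic electrophile.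
- Fallback: make the double substitution the aim. From 18 (2.2 equiv) and 19 with Cs2CO3 in DMF, methyl 3,3-bis(2,4,6-trimethoxyphenoxy)prop-2-enoate F3 would be formed, a stable ketene acetal without alkene geometry. Used in place of 20 in step 12, it would lose one aryloxide (recovered as 18) in the addition–elimination and rejoin the route at 22 by way of 21.

Step 10.
- Risk: base-induced self-condensation of 16 and slow O-alkylation by the hindered phenoxide of 15, with loss of the valuable tetramer.
- Fallback: build the keto ester by homologation. From 15, alkylation with methyl bromoacetate and K2CO3 in acetone would give methyl (CDEF-aryloxy)acetate F4. Saponification with LiOH would give (CDEF-aryloxy)acetic acid F5. Activation with 1,1'-carbonyldiimidazole and decarboxylative Claisen condensation with Mg(O2CCH2CO2tBu)2 would return to the route at 17.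

Step 4 (the same holds, to a smaller degree, for steps 6 and 8).
- Risk: oxidative degradation of the very electron-rich, doubly ortho-substituted phenoxide of 5 in the presence of copper, and reduction of the bromide when the coupling is slow.
- Fallback: a metal-free aromatic substitution. From 5, reaction with 4-fluoro-2,6-dimethoxybenzaldehyde and Cs2CO3 in DMSO at 100 to 120 °C, where the para formyl group activates the fluoride, returns directly to the route at 7. No compound outside the list is formed (F0).

Step 14.
- Risk: incomplete cleavage of thirteen methyl ethers, leaving partly methylated material, and oxidation of the free polyphenol during isolation.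
- Fallback: isolate through a stable derivative. From 24, the crude product of the BBr3 reaction would be acetylated with Ac2O and pyridine to the pentadecaacetate F6 of 25, which can be chromatographed and freed from under-demethylated material. Acid-catalysed methanolysis (AcCl cat., MeOH, argon) would then return to the route at 25.

## Further compounds

F1 | step 12 | 2-{[(E)-1,2-dichloroethenyl]oxy}-1,3,5-trimethoxybenzene | Cl/C=C(/Cl)Oc1c(OC)cc(OC)cc1OC
F2 | step 12 | methyl 3-(2,4,6-trimethoxyphenoxy)prop-2-ynoate | COC(=O)C#COc1c(OC)cc(OC)cc1OC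
F3 | step 11 | methyl 3,3-bis(2,4,6-trimethoxyphenoxy)prop-2-enoate | COC(=O)C=C(Oc1c(OC)cc(OC)cc1OC)Oc1c(OC)cc(OC)cc1OC
F4 | step 10 | methyl (2-{3,5-dimethoxy-4-[3,5-dimethoxy-4-(3,4,5-trimethoxyphenoxy)phenoxy]phenoxy}-3,4,5-trimethoxyphenoxy)acetate | COC(=O)COc1cc(OC)c(OC)c(OC)c1Oc1cc(OC)c(Oc2cc(OC)c(Oc3cc(OC)c(OC)c(OC)c3)c(OC)c2)c(OC)c1
F5 | step 10 | (2-{3,5-dimethoxy-4-[3,5-dimethoxy-4-(3,4,5-trimethoxyphenoxy)phenoxy]phenoxy}-3,4,5-trimethoxyphenoxy)acetic acid | OC(=O)COc1cc(OC)c(OC)c(OC)c1Oc1cc(OC)c(Oc2cc(OC)c(Oc3cc(OC)c(OC)c(OC)c3)c(OC)c2)c(OC)c1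
F0 | step 4 | none | none
F6 | step 14 | pentadecaacetate of 25 (every hydroxyl as its acetate) | CC(=O)Oc1cc(OC(C)=O)c(Oc2cc(OC(C)=O)c(Oc3cc(OC(C)=O)c(OC(C)=O)c(OC(C)=O)c3Oc3cc(OC(C)=O)c(Oc4cc(OC(C)=O)c(Oc5cc(OC(C)=O)c(OC(C)=O)c(OC(C)=O)c5)c(OC(C)=O)c4)c(OC(C)=O)c3)c(OC(C)=O)c2)c(OC(C)=O)c1
A1 | alternative 1 | (cyclopentadienyl)(4,5-dichloro-1,2,3-trimethoxybenzene)ruthenium hexafluorophosphate | COc1cc(Cl)c(Cl)c(OC)c1OC.[cH-]1cccc1.[Ru+2].F[P-](F)(F)(F)(F)F
A2 | alternative 1 | 2,6-dimethoxy-4-(2,4,6-trimethoxyphenoxy)phenol (AB phenol) | COc1cc(OC)c(Oc2cc(OC)c(O)c(OC)c2)c(OC)c1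
A3 | alternative 1 | 3,5-dimethoxy-4-[3,5-dimethoxy-4-(3,4,5-trimethoxyphenoxy)phenoxy]phenol (DEF phenol) | Oc1cc(OC)c(Oc2cc(OC)c(Oc3cc(OC)c(OC)c(OC)c3)c(OC)c2)c(OC)c1
A4 | alternative 1 | cyclopentadienylruthenium hexafluorophosphate complex of the permethylated hexamer, metal on ring C | COc1cc(OC)c(Oc2cc(OC)c(Oc3cc(OC)c(OC)c(OC)c3Oc3cc(OC)c(Oc4cc(OC)c(Oc5cc(OC)c(OC)c(OC)c5)c(OC)c4)c(OC)c3)c(OC)c2)c(OC)c1.[cH-]1cccc1.[Ru+2].F[P-](F)(F)(F)(F)F
A5 | alternative 2 | hexamer decaaldehyde with formyl groups at A2, A6, B3, B5, C3, C5, D3, D5, E3 and E5 and five methyl ethers | COc1cc(C=O)c(Oc2cc(C=O)c(Oc3cc(C=O)c(OC)c(C=O)c3Oc3cc(C=O)c(Oc4cc(C=O)c(Oc5cc(OC)c(OC)c(OC)c5)c(C=O)c4)c(C=O)c3)c(C=O)c2)c(C=O)c1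
A6 | alternative 2 | hexamer decaphenol with five methyl ethers | COc1cc(O)c(Oc2cc(O)c(Oc3cc(O)c(OC)c(O)c3Oc3cc(O)c(Oc4cc(O)c(Oc5cc(OC)c(OC)c(OC)c5)c(O)c4)c(O)c3)c(O)c2)c(O)c1
A7 | alternative 3 | 2-(ethynyloxy)-1,3-dimethoxy-5-(2,4,6-trimethoxyphenoxy)benzene | COc1cc(OC)c(Oc2cc(OC)c(OC#C)c(OC)c2)c(OC)c1
A8 | alternative 3 | 4-[(tert-butyldimethylsilyl)oxy]-2-{3,5-dimethoxy-4-[3,5-dimethoxy-4-(3,4,5-trimethoxyphenoxy)phenoxy]phenoxy}-3-methoxycyclobut-2-en-1-one (racemic) | COC1=C(Oc2cc(OC)c(Oc3cc(OC)c(Oc4cc(OC)c(OC)c(OC)c4)c(OC)c3)c(OC)c2)C(=O)C1O[Si](C)(C)C(C)(C)C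
A9 | alternative 3 | protected hexamer with free C3 phenol and C4 tert-butyldimethylsilyl ether | COc1cc(OC)c(Oc2cc(OC)c(Oc3cc(O)c(O[Si](C)(C)C(C)(C)C)c(OC)c3Oc3cc(OC)c(Oc4cc(OC)c(Oc5cc(OC)c(OC)c(OC)c5)c(OC)c4)c(OC)c3)c(OC)c2)c(OC)c1
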